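The data come from a simulation from invented constants; noise was put on by code.

The target in the ochre run is still climbing, at 35.2% after 10.0 s, when the substrate reads 0.3%, so something unread stands between them. Violet and ochre then level off short of the whole charge.

| flask | substrate | gas | temperature | remark | time |
|---|---|---|---|---|---|
| violet | 0.050 M | 5.9 mM (held) | 42 °C | run made earlier |  |
| ochre | 0.075 M | 5.9 mM (held) | 59 °C | run made earlier |  |
| birch | 0.10 M | 5.9 mM (held) | 65 °C |  | 5.0 min |
| oak | 0.10 M | 5.9 mM (held) | 35 °C |  | 5.0 min |

violet run (percent of the substrate charged)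

| time / min | target / % | substrate / % |
|---|---|---|
| 0.250 | 28.1 | 24.3 |
| 0.833 | 58.9 | 0.9 |
| 1.33 | 59.0 | 0.6 |
| 2.00 | 59.2 | 1.0 |
| 3.00 | 58.8 | 0 |

ochre run (percent of the substrate charged)

| time / s | target / % | substrate / % |
|---|---|---|
| 10.0 | 35.2 | 0.3 |
| 15.0 | 50.7 | 0 |
| 25.0 | 76.3 | 0.9 |
| 40.0 | 88.3 | 0 |
| 60.0 | 90.1 | 0.2 |

(scatter of a reading: 0.5 percentage points)

- at the start none of the gas is in solution
- a reading or a percentage of target counts all its forms, free or not

- which of the two ends with the higher amount of target, in percent of the substrate charged ("neither" if they lie within 2 percentage points) (birch / oak / neither)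
- target at the end, in percent of the substrate charged, birch
- target at the end, in percent of the substrate charged, oak

I call the target fraction at the last reading over the remaining fraction the split. Violet and ochre give:

S(violet) = 1.43 at 42 °C

S(ochre) = 9.10 at 59 °C

I carry one quantity, the doubling step, the temperature rise that doubles the split:

D = 6.36 K

Stepping from the nearer run gives:

S(birch) = 17.5, target 94.6%

S(oak) = 0.666, target 40.0%

The charges differ too, so D is a reading with that doubt inside it. The weak link, though, is time: does cold oak reach its plateau? Violet was level by 0.833 min. Scaled to oak's charge, that is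

1.67 min

which is shorter than 5.0 min. That leaves a factor of 2.99 to pay for oak being colder than violet. I commit to these figures.

The forecast names birch, with 94% for birch and 41% for oak, “attributing the change to temperature” as I do.

The flask gives birch: birch 95.2%, oak 40.0%.

    substrate → intermediate (k = 0.0480 s⁻¹, Ea = 80.0 kJ mol⁻¹)
    partner + intermediate → target (k = 13.0 M⁻¹ s⁻¹, Ea = 37.0 kJ mol⁻¹)
    gas ⇌ partner, rate k3*(csat - [partner]) (kL = 0.740 s⁻¹)
    crystals ⇌ target, rate k4*(cs4 - [target]) while solid is left; crystals form when [target] > cs4 (solubility = 0.0720 M, k = 11.0 s⁻¹)
    target ⇌ isomer of the product (K = 1.50, k = 0.0250 s⁻¹, Ea = 92.0 kJ mol⁻¹, ΔH = −90.0 kJ mol⁻¹)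
    (constants at 35 °C)

Taken away, the conversion of target into isomer of the product lifts oak from 40.0% to >99.9%. In oak the loss in my split is that isomer, and oak's split is an equilibrium between target and isomer (thermodynamic control). Oak's relaxation half-life, 0.277 min, is short against 5.0 min, and its split ends at 0.667 beside the 0.666 stepped by D. A repeat of oak at 20 °C stands apart from D: D asks for a split of 0.130, but after 5.00 min that flask holds 47.3% target to 45.2% isomer, a ratio of target over isomer of 1.05, with 5.4% of the substrate still there.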